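**Plan**

1. Retrosynthesis: ring C is opened across O1–C2 and C3–C4 (retro hetero-Diels–Alder) to a ring-B styrene and an o-quinoid α-oxoketene of ring A, which is stored as the acetonide of the ring-A hydroxy acid. The C8–CH2 bond is cut next (Negishi coupling), then the Cα–CH2 bond of the side chain (auxiliary-controlled dienolate alkylation).
2. Enabling feature: in ring C the atoms O1–C8a=C4a–C4(=O) form a 1-oxadiene at the acid oxidation level, which is an α-oxoketene once ring A is dearomatised. C2 is benzylic to the 2,4-dioxygenated ring B, so the C2=C3 unit of the styrene is an electron-rich, polarised alkene.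
3. Forward order: side chain (steps 1–6), ring-A acetonide (7–9), union at C8 (10), styrene (11–12). Ring C is closed last, with ring B attached in the same step (13), then resolution at C2 (14) and desilylation (15).
4. Stereochemistry: the side-chain centre comes from the (S)-4-benzyl oxazolidinone auxiliary in step 2. C2 is formed without control in step 13 and is made 2S by a catalyst-controlled kinetic resolution in step 14.
5. Helpers: the acetonide ring (leaves as acetone in step 13), the 5-O-silyl cap (shields C6 in step 9 and blocks the second ketene tautomer in step 13) and the other silyl ethers; all are gone after step 15.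

Key step: step 13

Remark: the acetonide of 2,4,6-trihydroxybenzoic acid used in step 7 is taken as purchased. The side-chain stereocentre keeps its arrangement in space from step 2 onward; its descriptor changes from S to R in step 10 only because the priorities change when CH2–metal becomes CH2–aryl. The two C2 epimers formed in step 13 are carried as one numbered compound.

**Route**

Step 1
Reactants: 1 (S)-4-benzyl-1,3-oxazolidin-2-one; 2 3-methylbut-2-enoyl chloride
Product: 4 N-(3-methylbut-2-enoyl) oxazolidinone, via N-lithio oxazolidinone 3 (not isolated)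
Conditions: n-BuLi, THF, −78 °C; then 2, −78 to 0 °C
Reagents that add atoms: none
Why: N-acylation of a lithiated oxazolidinone with an acid chloride is standard, and the low temperature should prevent deconjugation of the enoyl group.

Step 2
Reactants: 4 N-(3-methylbut-2-enoyl) oxazolidinone; 5 1-bromo-3-methylbut-2-ene
Product: 7 (2S)-2-isopropenyl-5-methylhex-4-enoyl oxazolidinone, via sodium dienolate 6 (not isolated)
Conditions: NaN(SiMe3)2, THF, −78 °C; then 5, −78 to −45 °C; AcOH quench at −78 °C
Reagents that add atoms: none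
Why: Evans deconjugative α-alkylation, in which γ-deprotonation gives the chelated (Z)-dienolate that should react at its α-carbon with the allylic bromide on the face opposite the benzyl group, setting the side-chain stereocentre.

Step 3
Reactants: 7 (2S)-2-isopropenyl-5-methylhex-4-enoyl oxazolidinone
Product: 8 epoxy imide (both epoxide epimers)
Conditions: mCPBA (1.05 equiv), NaHCO3, CH2Cl2, −10 to 0 °C
Reagents that add atoms: mCPBA O=C(OO)c1cccc(Cl)c1
Why: Prilezhaev epoxidation should take the electron-rich trisubstituted alkene and spare the 1,1-disubstituted isopropenyl group, which is further deactivated by the neighbouring acyl group; the uncontrolled epoxide centre is erased in step 4.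

Step 4
Reactants: 8 epoxy imide
Product: 9 (2S)-5-methyl-2-(prop-1-en-2-yl)hexane-1,5-diol
Conditions: LiAlH4, THF, 0 °C then 40 °C; aq. potassium sodium tartrate work-up
Reagents that add atoms: none
Why: hydride reduction should cleave the imide to the primary alcohol (releasing the auxiliary) and open the trisubstituted epoxide by SN2 attack at its less substituted carbon to give the tertiary alcohol, without touching the stereocentre.

Step 5
Reactants: 9 (2S)-5-methyl-2-(prop-1-en-2-yl)hexane-1,5-diol
Product: 10 (5S)-6-iodo-2-methyl-5-(prop-1-en-2-yl)hexan-2-ol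
Conditions: I2, PPh3, imidazole, CH2Cl2, 0 °C
Reagents that add atoms: iodine II
Why: Appel-type iodination should convert only the primary alcohol, because the tertiary alcohol cannot be displaced by SN2 under these conditions.

Step 6
Reactants: 10 (5S)-6-iodo-2-methyl-5-(prop-1-en-2-yl)hexan-2-ol
Product: 11 triethylsilyl ether of 10
Conditions: Et3SiOTf, 2,6-lutidine, CH2Cl2, −78 to 0 °C
Reagents that add atoms: triethylsilyl triflate CC[Si](CC)(CC)OS(=O)(=O)C(F)(F)F
Why: silyl triflate silylation of a hindered tertiary alcohol is standard; the cap is needed for the lithiation in step 10 and keeps the alcohol from trapping the ketene in step 13.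

Step 7
Reactants: 12 5,7-dihydroxy-2,2-dimethyl-4H-1,3-benzodioxin-4-one
Product: 13 5-hydroxy-7-methoxy-2,2-dimethyl-4H-1,3-benzodioxin-4-one
Conditions: MeOH, PPh3, DIAD, THF, 0 °C to rt
Reagents that add atoms: methanol CO
Why: Mitsunobu etherification should methylate only the 7-OH, because the 5-OH is held in a hydrogen bond to the C4 carbonyl.

Step 8
Reactants: 13 5-hydroxy-7-methoxy-2,2-dimethyl-4H-1,3-benzodioxin-4-one
Product: 14 5-O-TBS ether of 13
Conditions: t-BuMe2SiOTf, 2,6-lutidine, CH2Cl2, 0 °C
Reagents that add atoms: tert-butyldimethylsilyl triflate CC(C)(C)[Si](C)(C)OS(=O)(=O)C(F)(F)F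
Why: the reactive silyl triflate should silylate the hydrogen-bonded phenol, and the bulky ether shields C6 for step 9 and removes the second ketene tautomer in step 13.

Step 9
Reactants: 14 5-O-TBS ether of 13
Product: 15 8-bromo-5-O-TBS-7-methoxy acetonide
Conditions: NBS, MeCN, 0 °C, dark
Reagents that add atoms: N-bromosuccinimide O=C1CCC(=O)N1Br
Why: electrophilic aromatic bromination is expected at C8, which is para to the silyloxy group and flanked by the small ring oxygen, rather than at C6 between OTBS and OMe, in line with the C8 preference of 5,7-dialkoxy benzopyranones.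

Step 10
Reactants: 11 triethylsilyl ether of 10; 15 8-bromo-5-O-TBS-7-methoxy acetonide
Product: 18 8-alkyl acetonide, via alkyllithium 16 (not isolated), via alkylzinc chloride 17 (not isolated)
Conditions: 11, t-BuLi (2.1 equiv), Et2O, −78 °C; ZnCl2, THF, −78 °C to rt; then 15, Pd(OAc)2 (5 mol %), SPhos (10 mol %), THF, 50 °C
Reagents that add atoms: none
Why: Negishi coupling, in which iodine–lithium exchange (non-radical, so the homoallylic chain should not rearrange) and transmetalation give a primary alkylzinc that tolerates the lactone, while the bulky biarylphosphine lets zerovalent palladium insert into the hindered C8–Br bond; the stereocentre is not involved.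

Step 11
Reactants: 19 2,4-dihydroxybenzaldehyde
Product: 20 2,4-bis(tert-butyldimethylsilyloxy)benzaldehyde
Conditions: t-BuMe2SiCl (2.5 equiv), imidazole, DMF, rt
Reagents that add atoms: tert-butyldimethylsilyl chloride CC(C)(C)[Si](C)(C)Cl
Why: standard silylation of both phenols, with excess reagent to overcome the hydrogen-bonded ortho hydroxyl.

Step 12
Reactants: 20 2,4-bis(tert-butyldimethylsilyloxy)benzaldehyde
Product: 21 2,4-bis(tert-butyldimethylsilyloxy)styrene
Conditions: Ph3PCH3Br, NaN(SiMe3)2, THF, 0 °C; then 20, −78 to 0 °C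
Reagents that add atoms: methyltriphenylphosphonium bromide C[P+](c1ccccc1)(c1ccccc1)c1ccccc1.[Br-]
Why: Wittig methylenation of an aryl aldehyde, run with a non-nucleophilic base at low temperature so that the aryl silyl ethers should survive.

Step 13
Reactants: 18 8-alkyl acetonide; 21 2,4-bis(tert-butyldimethylsilyloxy)styrene
Product: 23 tetrasilyl flavanone (C2 epimer pair), via o-quinoid ketene 22 (not isolated)
Conditions: hν (300 nm), 21 (5 equiv), CH2Cl2 (0.01 M in 18), Ar, 0 °C
Reagents that add atoms: none
Why: Proposed new method: light is known to cleave 2,2-dimethyl-1,3-benzodioxin-4-ones in a retro-(4+2) step to acetone and an o-quinoid α-oxoketene (22; so far trapped with alcohols and amines), and α-oxoketenes are known to add enol ethers across their O=C–C=C unit to give 2,3-dihydro-4H-pyran-4-ones, which is the closest known reaction type; here the comparably electron-rich 2,4-bis(silyloxy)styrene 21 is proposed as the 2π partner. The electrophilic ketene carbon (C4) should bond to the terminal CH2 of 21 (C3) and the quinone oxygen on C8a to the benzylic carbon (C2), where positive charge is stabilised by the ortho and para silyloxy groups, so the orientation is set by polarity and the return of aromaticity to ring A drives the step. Ring C is closed by this intermolecular inverse-demand (4+2) hetero-Diels–Alder cycloaddition, concerted but asynchronous (at the limit a phenoxide and benzylic cation pair that collapses). C2 is the only new stereocentre and nothing controls it reliably, since the alkene is achiral and the side-chain centre is five bonds away, so both C2 epimers are expected and C2 is settled in step 14. The step needs site selectivity for closure through the oxygen next to C8, secured by the silyl cap on the other ortho oxygen (no second ketene tautomer), and chemoselectivity for the styrene over the isopropenyl group (not nucleophilic enough, and its intramolecular addition would need a bridge across ring A), over the capped tertiary alcohol and over ketene dimerisation (low stationary concentration, excess 21).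

Step 14
Reactants: 23 tetrasilyl flavanone (C2 epimer pair)
Product: 24 (2S)-tetrasilyl flavanone
Conditions: Cp*RhCl[(R,R)-TsDPEN] (1 mol %; Cp* = C5Me5, TsDPEN = TsNCHPhCHPhNH2), HCO2H/Et3N (5:2), EtOAc, rt, to about 50% conversion; chromatography
Reagents that add atoms: none
Why: Noyori-type asymmetric transfer hydrogenation used as a kinetic resolution, a reaction known for racemic flavanones; the (R,R) catalyst is expected, from its usual sense on aryl ketones, to reduce the (2R) epimer to the cis-(2R,4R)-flavan-4-ol and leave the (2S) ketone 24 (at most half of 23), while the isolated alkene and the silyl ethers should be inert.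

Step 15
Reactants: 24 (2S)-tetrasilyl flavanone
Product: 25 CNP0106344.1
Conditions: HF·pyridine, pyridine, THF, 0 °C to rt
Reagents that add atoms: none
Why: buffered fluoride should cleave the three aryl silyl ethers and the tertiary triethylsilyl ether without base (which would open ring C by E1cB to the chalcone and scramble C2) and without strong acid (which would cyclise the tertiary alcohol onto the isopropenyl group).

**Compound list**

1 | (S)-4-benzyl-1,3-oxazolidin-2-one | O=C1N[C@@H](Cc2ccccc2)CO1 | starting material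
2 | 3-methylbut-2-enoyl chloride | CC(C)=CC(=O)Cl | starting material
3 | lithium (S)-4-benzyl-2-oxo-1,3-oxazolidin-3-ide | [Li]N1[C@@H](Cc2ccccc2)COC1=O | intermediate
4 | (S)-4-benzyl-3-(3-methylbut-2-enoyl)-1,3-oxazolidin-2-one | CC(C)=CC(=O)N1[C@@H](Cc2ccccc2)COC1=O | intermediate
5 | 1-bromo-3-methylbut-2-ene | CC(C)=CCBr | starting material
6 | sodium (Z)-dienolate of 4 | C=C(C)/C=C(\O[Na])N1[C@@H](Cc2ccccc2)COC1=O | intermediate
7 | (S)-4-benzyl-3-[(2S)-5-methyl-2-(prop-1-en-2-yl)hex-4-enoyl]-1,3-oxazolidin-2-one | C=C(C)[C@H](CC=C(C)C)C(=O)N1[C@@H](Cc2ccccc2)COC1=O | intermediate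
8 | (S)-4-benzyl-3-[(2S)-3-(3,3-dimethyloxiran-2-yl)-2-(prop-1-en-2-yl)propanoyl]-1,3-oxazolidin-2-one, both epoxide epimers | C=C(C)[C@H](CC1OC1(C)C)C(=O)N1[C@@H](Cc2ccccc2)COC1=O | intermediate
9 | (2S)-5-methyl-2-(prop-1-en-2-yl)hexane-1,5-diol | C=C(C)[C@H](CCC(C)(C)O)CO | intermediate
10 | (5S)-6-iodo-2-methyl-5-(prop-1-en-2-yl)hexan-2-ol | C=C(C)[C@H](CCC(C)(C)O)CI | intermediate
11 | triethyl{[(5S)-6-iodo-2-methyl-5-(prop-1-en-2-yl)hexan-2-yl]oxy}silane | C=C(C)[C@H](CCC(C)(C)O[Si](CC)(CC)CC)CI | intermediate
12 | 5,7-dihydroxy-2,2-dimethyl-4H-1,3-benzodioxin-4-one | CC1(C)OC(=O)c2c(O)cc(O)cc2O1 | starting material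
13 | 5-hydroxy-7-methoxy-2,2-dimethyl-4H-1,3-benzodioxin-4-one | CC1(C)OC(=O)c2c(O)cc(OC)cc2O1 | intermediate
14 | 5-[(tert-butyldimethylsilyl)oxy]-7-methoxy-2,2-dimethyl-4H-1,3-benzodioxin-4-one | CC1(C)OC(=O)c2c(O[Si](C)(C)C(C)(C)C)cc(OC)cc2O1 | intermediate
15 | 8-bromo-5-[(tert-butyldimethylsilyl)oxy]-7-methoxy-2,2-dimethyl-4H-1,3-benzodioxin-4-one | CC1(C)OC(=O)c2c(O[Si](C)(C)C(C)(C)C)cc(OC)c(Br)c2O1 | intermediate
16 | {(2S)-5-methyl-2-(prop-1-en-2-yl)-5-[(triethylsilyl)oxy]hexyl}lithium | C=C(C)[C@H](CCC(C)(C)O[Si](CC)(CC)CC)C[Li] | intermediate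
17 | {(2S)-5-methyl-2-(prop-1-en-2-yl)-5-[(triethylsilyl)oxy]hexyl}zinc chloride | C=C(C)[C@H](CCC(C)(C)O[Si](CC)(CC)CC)C[Zn]Cl | intermediate
18 | 5-[(tert-butyldimethylsilyl)oxy]-7-methoxy-2,2-dimethyl-8-{(2R)-5-methyl-2-(prop-1-en-2-yl)-5-[(triethylsilyl)oxy]hexyl}-4H-1,3-benzodioxin-4-one | C=C(C)[C@H](CCC(C)(C)O[Si](CC)(CC)CC)Cc1c(OC)cc(O[Si](C)(C)C(C)(C)C)c2c1OC(C)(C)OC2=O | intermediate
19 | 2,4-dihydroxybenzaldehyde | O=Cc1ccc(O)cc1O | starting material
20 | 2,4-bis[(tert-butyldimethylsilyl)oxy]benzaldehyde | O=Cc1ccc(O[Si](C)(C)C(C)(C)C)cc1O[Si](C)(C)C(C)(C)C | intermediate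
21 | 2,4-bis[(tert-butyldimethylsilyl)oxy]-1-ethenylbenzene | C=Cc1ccc(O[Si](C)(C)C(C)(C)C)cc1O[Si](C)(C)C(C)(C)C | intermediate
22 | 5-[(tert-butyldimethylsilyl)oxy]-3-methoxy-2-{(2R)-5-methyl-2-(prop-1-en-2-yl)-5-[(triethylsilyl)oxy]hexyl}-6-(oxomethylidene)cyclohexa-2,4-dien-1-one | C=C(C)[C@H](CCC(C)(C)O[Si](CC)(CC)CC)CC1=C(OC)C=C(O[Si](C)(C)C(C)(C)C)C(=C=O)C1=O | intermediate
23 | (2RS)-2-{2,4-bis[(tert-butyldimethylsilyl)oxy]phenyl}-5-[(tert-butyldimethylsilyl)oxy]-7-methoxy-8-{(2R)-5-methyl-2-(prop-1-en-2-yl)-5-[(triethylsilyl)oxy]hexyl}-2,3-dihydro-4H-chromen-4-one, both C2 epimers | C=C(C)[C@H](CCC(C)(C)O[Si](CC)(CC)CC)Cc1c(OC)cc(O[Si](C)(C)C(C)(C)C)c2c1OC(c1ccc(O[Si](C)(C)C(C)(C)C)cc1O[Si](C)(C)C(C)(C)C)CC2=O | intermediate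
24 | (2S)-2-{2,4-bis[(tert-butyldimethylsilyl)oxy]phenyl}-5-[(tert-butyldimethylsilyl)oxy]-7-methoxy-8-{(2R)-5-methyl-2-(prop-1-en-2-yl)-5-[(triethylsilyl)oxy]hexyl}-2,3-dihydro-4H-chromen-4-one | C=C(C)[C@H](CCC(C)(C)O[Si](CC)(CC)CC)Cc1c(OC)cc(O[Si](C)(C)C(C)(C)C)c2c1O[C@H](c1ccc(O[Si](C)(C)C(C)(C)C)cc1O[Si](C)(C)C(C)(C)C)CC2=O | intermediate
25 | (2S)-2-(2,4-dihydroxyphenyl)-5-hydroxy-8-[(2R)-5-hydroxy-5-methyl-2-(prop-1-en-2-yl)hexyl]-7-methoxy-2,3-dihydro-4H-chromen-4-one (CNP0106344.1) | C=C(C)[C@H](CCC(C)(C)O)Cc1c(OC)cc(O)c2c1O[C@H](c1ccc(O)cc1O)CC2=O | target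

**Count and risks**

Total step count: 15. Longest linear sequence: 10 steps (steps 1–6, 10, 13, 14, 15).

Steps most likely to fail:

- Step 13 (photochemical ketene cycloaddition). The styrene and the flavanone product may absorb the light, or the ketene may dimerise or re-add acetone faster than it adds the alkene. Fallback with known chemistry, building ring C stepwise: from 18, MeLi (THF, −78 °C) opens the acetonide to the 2-hydroxyaryl methyl ketone F1. Its dianion (LiN(SiMe3)2, THF, −78 °C) adds to aldehyde 20 to give the β-hydroxy ketone F2 (aldol addition). PPh3 and DIAD (Mitsunobu etherification) then close the O1–C2 bond and give 23, where the route is rejoined.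

- Step 14 (kinetic resolution). The catalyst may discriminate poorly between the C2 epimers because the ketone is crowded by the 5-silyloxy group and the ortho-silyloxy ring B, the hydride transfer may be slow, or aryl silyl ethers may be lost in formic acid. Fallback that sets C2 by catalyst-controlled ring closure instead of resolution: from 18, the lithium enolate of allyl acetate (LiN(i-Pr)2, THF, −78 °C) gives the allyl β-keto ester F3. Knoevenagel condensation with 20 (piperidine, AcOH, toluene) gives the alkylidene β-keto ester F4. A cinchona-alkaloid thiourea (the pseudo-enantiomer that leads to 2S) catalyses the enantioselective oxa-Michael closure to the 3-allyloxycarbonyl flavanone F5. Pd(PPh3)4 and morpholine remove the allyl ester with loss of CO2 and give 24 directly.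

- Step 10 (Negishi coupling). Oxidative addition into the doubly ortho-oxygenated, electron-rich C8–Br bond may be slow, so that protonation or β-hydride loss of the alkylzinc wins. Fallback that changes the transmetalating partner to boron: alkyllithium 16 is trapped with B-methoxy-9-BBN to give the lithium alkyl borate F6, which is coupled with 15 in a B-alkyl Suzuki–Miyaura reaction (PdCl2(dppf), K3PO4, DMF/THF/H2O, rt) to give 18.

**Further compounds**

F1 | step 13 | 1-{6-[(tert-butyldimethylsilyl)oxy]-2-hydroxy-4-methoxy-3-[(2R)-5-methyl-2-(prop-1-en-2-yl)-5-(triethylsilyloxy)hexyl]phenyl}ethan-1-one | C=C(C)[C@H](CCC(C)(C)O[Si](CC)(CC)CC)Cc1c(OC)cc(O[Si](C)(C)C(C)(C)C)c(C(C)=O)c1O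
F2 | step 13 | β-hydroxy ketone from F1 and 20 (both carbinol epimers) | C=C(C)[C@H](CCC(C)(C)O[Si](CC)(CC)CC)Cc1c(OC)cc(O[Si](C)(C)C(C)(C)C)c(C(=O)CC(O)c2ccc(O[Si](C)(C)C(C)(C)C)cc2O[Si](C)(C)C(C)(C)C)c1O
F3 | step 14 | allyl 3-aryl-3-oxopropanoate from 18 (aryl = ring A with free C8a hydroxyl) | C=C(C)[C@H](CCC(C)(C)O[Si](CC)(CC)CC)Cc1c(OC)cc(O[Si](C)(C)C(C)(C)C)c(C(=O)CC(=O)OCC=C)c1O
F4 | step 14 | alkylidene β-keto ester from F3 and 20 | C=C(C)[C@H](CCC(C)(C)O[Si](CC)(CC)CC)Cc1c(OC)cc(O[Si](C)(C)C(C)(C)C)c(C(=O)C(=Cc2ccc(O[Si](C)(C)C(C)(C)C)cc2O[Si](C)(C)C(C)(C)C)C(=O)OCC=C)c1O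
F5 | step 14 | (2S)-3-allyloxycarbonyl derivative of 24 (both C3 epimers) | C=C(C)[C@H](CCC(C)(C)O[Si](CC)(CC)CC)Cc1c(OC)cc(O[Si](C)(C)C(C)(C)C)c2c1O[C@H](c1ccc(O[Si](C)(C)C(C)(C)C)cc1O[Si](C)(C)C(C)(C)C)C(C(=O)OCC=C)C2=O
F6 | step 10 | lithium B-methoxy-B-alkyl-9-borabicyclo[3.3.1]nonane borate from 16 | [Li+].CO[B-]1(C[C@@H](CCC(C)(C)O[Si](CC)(CC)CC)C(C)=C)C2CCCC1CCC2
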